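Minutes per half-life are the unit in which Ada and Ben argue over this flask.

| setting | ash | cedar | flask |
|---|---|---|---|
| starting material | 0.25 M | 0.25 M | 0.25 M |
| partner | 1.1 equiv | 1.1 equiv | 1.10 equiv |
| protic impurity | 0.125 M | 0.125 M | 0.125 M |
| free catalyst | 0.13 mol% | 0.3 mol% | 0.2 mol% |
| remark | run made earlier | run made earlier |  |

| run | time / min | product / % | starting material / % |
|---|---|---|---|
| ash | 0.833 | 2 | 94 |
| ash | 2.00 | 7 | 93 |
| ash | 4.00 | 10 | 88 |
| ash | 6.00 | 16 | 86 |
| cedar | 1.50 | 10 | 90 |
| cedar | 3.00 | 19 | 79 |
| cedar | 5.00 | 30 | 70 |
| cedar | 6.00 | 34 | 63 |

(each reading ± 2 percentage points)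

- the analysis behind the earlier runs scatters by 2 percentage points, standard deviation
- no earlier run changes the charge of partner; that part of a forecast is a guess

- apparent order in free catalyst when 50% of the starting material are converted (percent change of the rate of making product for one percent more free catalyst charged)
- factor on the rate of making product when 50% of the starting material are converted if partner is charged twice over

Ada holds a pseudo-first-order view. Starting material decays with a constant in proportion to free catalyst, and [partner] is a bystander. The cedar run shows 34% product after 6.00 min, so on her view its half-life reads 10.0 min. Scaled to the flask's loading, that gives 15.0 min. Call this the clock: the half-life of starting material, taken as inversely proportional to the loading.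

Ada tests it on the ash run. There the clock reads 23.1 min, which puts product at 16.5% after 6.00 min. Ash read 16%, with a scatter of 2 percentage points. So Ada says order one in free catalyst, and a factor of one for doubled partner.

Ben holds that partner is a true first-order reagent. Doubling the charge takes partner at 50% conversion from 0.6 to 1.7 equivalents. So he says 2.8-fold.

The forecast leans towards Ada, with 1.05 for the order and 1.4 for the doubling, the second “largely a guess”.

The flask gives 1.2 and 1.65, so partner is no bystander and Ada loses, though Ben's 2.8 is not reached either. The flask reaches 50% conversion at 14.2 min, against her clock of 15.0 min.

    starting material + free catalyst → catalyst intermediate A (k = 490 L mol⁻¹ min⁻¹)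
    partner + protic impurity → quenched reagent (k = 0.290 L mol⁻¹ min⁻¹)
    catalyst intermediate C → by-product + catalyst intermediate D (k = 130 min⁻¹)
    partner + catalyst intermediate A ⇌ catalyst intermediate B (K = 1.20 L mol⁻¹, k = 950 L mol⁻¹ min⁻¹)
    catalyst intermediate B ⇌ catalyst intermediate C (K = 3.10, k = 1200 min⁻¹)
    catalyst intermediate D → free catalyst + product (k = 96.0 min⁻¹)

Ada keeps the early flask. Her clock puts product at 20.6% after 5.00 min, and the flask then holds 21.0%, with free catalyst at 19.9% of its charge. Counted to 50.0 min, the clock leaves 9.92% of the starting material. The flask holds 20.5%, with partner down to 0.416% of its charge and catalyst intermediate A, the resting state, at 98.2% of the catalyst. Part of partner's weight comes from reversible binding: in a run without the reverse step from catalyst intermediate B to partner and catalyst intermediate A, the apparent order in partner falls from 1.4 to 0.50.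

(The runs come from a simulation from invented constants, and the scatter is random.)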